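**Strategy.** The furanone oxygen that links C3 to C10 is read as the ester oxygen of a nine-membered lactone. Disconnecting C2–C3 opens the ten-membered carbocycle (C1–C10) into a C10 tertiary α-acyloxy methyl ketone whose acyl group is the (Z)-C3–C4=C5 enoate. In the forward sense one enolate acylation (O-to-C acyl transfer, then loss of water) makes C2–C3 and closes both the furanone and the carbocycle without touching a stereocentre. The precursor is the γ-lactone/nine-membered lactone 27, assembled from (R)-citramalic acid (C8–C10, C1, C14), an Evans succinate aldol (C7, C8), Felkin vinylation (C6) and ring-closing metathesis (C4=C5).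

Key step: step 18

**Remarks on the chemistry (assumptions and design points)**
- Numbering: C1 furanone C=O; C2=C3 (ring O on C3); C4=C5 (C15 on C4); C6 lactone O–CH; C7; C8 ester O–CH; C9 CH2; C10 quaternary (C14 methyl); C11 (C13 methylene); C12 lactone C=O.
- Assumption: C1 is carried from step 3 to step 12 as a carbinol of uncontrolled configuration and is written without descriptor; both epimers converge in step 13.
- Assumption: compounds 1, 9, 10, 18 and 22 are taken as commercial.
- (a) The lactone α-CH2 (C11) is a second enolisable carbon of the precursor and can reach C3. The key step therefore relies on kinetic selectivity for the methyl ketone, not on the absence of other α-hydrogens.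
- (b) O8 carries TIPS, not TBS, to survive the acid of step 12 and to resist silyl migration in step 18.
- (c) C12 is a tert-butyl ester and O8 is silylated before O6 exists, so only the 6,12-lactone can form.
- (d) The acetyl group is masked as a diol acetonide until after the Grignard step.
- (e) The aldol needs the (R)-configured auxiliary.

**Route**

Step 1
Reactants: 1 (R)-citramalic acid
Product: 2 2-[(4R)-2,2,4-trimethyl-5-oxo-1,3-dioxolan-4-yl]acetic acid
Conditions: Me2C(OMe)2, p-TsOH·H2O (cat.), acetone, rt
Reagents that add atoms: 2,2-dimethoxypropane, COC(C)(C)OC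
Why: Acid-catalysed acetalisation ties the α-hydroxy acid up as the five-membered dioxolanone, which is preferred over the six-membered alternative through the distal carboxyl, so that only the CH2CO2H group (future C9–C8) stays free and the C10 stereocentre of the chiral pool is carried unchanged.

Step 2
Reactants: 2 2-[(4R)-2,2,4-trimethyl-5-oxo-1,3-dioxolan-4-yl]acetic acid
Product: 4 (3R)-3-hydroxy-3-methyloxolan-2-one, via hydroxyethyl dioxolanone 3 (not isolated)
Conditions: BH3·SMe2, THF, 0 °C→rt; MeOH; then p-TsOH·H2O (cat.), CH2Cl2, rt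
Reagents that add atoms: none
Why: Borane reduces the free carboxylic acid chemoselectively beside the dioxolanone carbonyl, and acid-catalysed 5-exo transesterification of the resulting primary alcohol then releases acetone and gives the α-hydroxy-γ-butyrolactone in which C1 (lactone carbonyl) and C8 (OCH2) are differentiated.

Step 3
Reactants: 4 (3R)-3-hydroxy-3-methyloxolan-2-one
Product: 6 (3R)-3-methylpentane-1,3,4-triol (C4 epimers), via lactol 5 (not isolated)
Conditions: MeLi (2.2 equiv), THF, −78 °C; then MeOH, NaBH4, −78→0 °C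
Reagents that add atoms: methyllithium, C[Li]
Why: After deprotonation of the hydroxyl, mono-addition of methyllithium to the lactone should stop at the tetrahedral stage at −78 °C (lactone-to-lactol conversion) and borohydride reduction of the ring-opened hydroxy ketone in the same pot gives the triol, whose new carbinol centre C1 is only a temporary mask of the acetyl carbonyl and is therefore left uncontrolled.

Step 4
Reactants: 6 (3R)-3-methylpentane-1,3,4-triol
Product: 7 2-[(4R)-2,2,4,5-tetramethyl-1,3-dioxolan-4-yl]ethan-1-ol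
Conditions: Me2C(OMe)2, PPTS (cat.), acetone, rt
Reagents that add atoms: 2,2-dimethoxypropane, COC(C)(C)OC
Why: Thermodynamically controlled acetonide formation should select the 1,2-diol (dioxolane) because the 1,3-dioxane through the primary hydroxyl would carry a 1,3-diaxial methyl/methyl contact at the quaternary carbon, which leaves the primary alcohol free and masks both the C10 hydroxyl and the C1 carbinol.

Step 5
Reactants: 7 2-[(4R)-2,2,4,5-tetramethyl-1,3-dioxolan-4-yl]ethan-1-ol
Product: 8 2-[(4R)-2,2,4,5-tetramethyl-1,3-dioxolan-4-yl]acetaldehyde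
Conditions: Dess–Martin periodinane, NaHCO3, CH2Cl2, 0 °C→rt
Reagents that add atoms: none
Why: Dess–Martin oxidation of the primary alcohol gives the C8 aldehyde under buffered, non-basic conditions that avoid β-elimination of the C10 oxygen and leave the acetonide intact.

Step 6
Reactants: 9 mono-tert-butyl succinate; 10 (4R)-4-benzyl-1,3-oxazolidin-2-one
Product: 12 tert-butyl 4-[(4R)-4-benzyl-2-oxo-1,3-oxazolidin-3-yl]-4-oxobutanoate, via pivalic mixed anhydride 11 (not isolated)
Conditions: t-BuCOCl, Et3N, THF, −20 °C; then 10, LiCl, −20 °C→rt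
Reagents that add atoms: none
Why: N-Acylation of the oxazolidinone by the mixed pivalic anhydride (attack at the less hindered carbonyl) gives the succinate imide, and the tert-butyl ester is used so that the aldol hydroxyl formed in step 7 cannot lactonise onto C12.

Step 7
Reactants: 12 tert-butyl 4-[(4R)-4-benzyl-2-oxo-1,3-oxazolidin-3-yl]-4-oxobutanoate; 8 2-[(4R)-2,2,4,5-tetramethyl-1,3-dioxolan-4-yl]acetaldehyde
Product: 14 tert-butyl (3R,4S)-3-{[(4R)-4-benzyl-2-oxo-1,3-oxazolidin-3-yl]carbonyl}-4-hydroxy-5-[(4R)-2,2,4,5-tetramethyl-1,3-dioxolan-4-yl]pentanoate, via dibutylboron enolate 13 (not isolated)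
Conditions: n-Bu2BOTf, i-Pr2NEt, CH2Cl2, 0 °C; then 8, −78→0 °C; pH 7 buffer, MeOH, H2O2
Reagents that add atoms: none
Why: Evans syn aldol reaction in which the (Z)-boron enolate of the imide (enolised at C7 only) adds to the aldehyde through a chair Zimmerman–Traxler transition state on the enolate face opposite the benzyl group of the (R)-auxiliary, which sets C7 and C8 (syn) in the absolute sense required.

Step 8
Reactants: 14 the aldol adduct
Product: 15 tert-butyl (3R,4S)-3-{[(4R)-4-benzyl-2-oxo-1,3-oxazolidin-3-yl]carbonyl}-5-[(4R)-2,2,4,5-tetramethyl-1,3-dioxolan-4-yl]-4-[(triisopropylsilyl)oxy]pentanoate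
Conditions: TIPSOTf, 2,6-lutidine, CH2Cl2, 0 °C→rt
Reagents that add atoms: triisopropylsilyl trifluoromethanesulfonate, CC(C)[Si](C(C)C)(C(C)C)OS(=O)(=O)C(F)(F)F
Why: Silylation of the hindered aldol hydroxyl with the silyl triflate blocks O8 before any other hydroxyl γ to C12 is unveiled, the triisopropylsilyl group being chosen for its stability to the acid of step 12.

Step 9
Reactants: 15 the silylated imide
Product: 16 tert-butyl (3S,4S)-3-(hydroxymethyl)-5-[(4R)-2,2,4,5-tetramethyl-1,3-dioxolan-4-yl]-4-[(triisopropylsilyl)oxy]pentanoate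
Conditions: LiBH4, MeOH (1 equiv), THF, 0 °C
Reagents that add atoms: none
Why: Reductive cleavage of the N-acyl oxazolidinone by lithium borohydride gives the C6 primary alcohol and returns the auxiliary, while the tert-butyl ester and the acetonide are not reduced.

Step 10
Reactants: 16 the primary alcohol
Product: 17 tert-butyl (3R,4S)-3-formyl-5-[(4R)-2,2,4,5-tetramethyl-1,3-dioxolan-4-yl]-4-[(triisopropylsilyl)oxy]pentanoate
Conditions: Dess–Martin periodinane, NaHCO3, CH2Cl2, 0 °C
Reagents that add atoms: none
Why: Buffered Dess–Martin oxidation should give the α-branched C6 aldehyde without epimerising C7, the aldehyde being used at once.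

Step 11
Reactants: 17 the C6 aldehyde; 18 vinylmagnesium bromide
Product: 19 tert-butyl (3S,4R)-4-hydroxy-3-{(1S)-2-[(4R)-2,2,4,5-tetramethyl-1,3-dioxolan-4-yl]-1-[(triisopropylsilyl)oxy]ethyl}hex-5-enoate
Conditions: THF, −78 °C; aq. NH4Cl
Reagents that add atoms: none
Why: Grignard addition under Felkin–Anh control, in which the nucleophile attacks anti to the largest α-substituent (the C8 branch with the bulky silyloxy group) while the CH2CO2t-Bu group lies next to the carbonyl oxygen, should favour the 6R carbinol (C6–O syn to C11), the tert-butyl ester being inert at −78 °C.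

Step 12
Reactants: 19 the allylic alcohol
Product: 20 (4S,5R)-4-{(1S,3R)-3,4-dihydroxy-3-methyl-1-[(triisopropylsilyl)oxy]pentyl}-5-ethenyloxolan-2-one
Conditions: p-TsOH·H2O (0.3 equiv), MeOH, 40 °C; then concentrate from toluene
Reagents that add atoms: none
Why: Acid catalysis closes the γ-lactone by 5-exo transesterification of the C6 hydroxyl onto the tert-butyl ester (with O8 blocked only the 6,12-lactone can form, and it is trans because C6–O and C11 are syn) and in the same operation removes the acetonide by transketalisation, the triisopropylsilyl ether being stable.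

Step 13
Reactants: 20 the lactone diol
Product: 21 (4S,5R)-5-ethenyl-4-{(1S,3R)-3-hydroxy-3-methyl-4-oxo-1-[(triisopropylsilyl)oxy]pentyl}oxolan-2-one
Conditions: IBX, DMSO, rt
Reagents that add atoms: none
Why: IBX oxidises the secondary C1 carbinol of the 1,2-diol to the ketone without glycol cleavage and cannot touch the tertiary C10 hydroxyl, so both C1 epimers converge on one α-ketol.

Step 14
Reactants: 22 ethyl 2-(hydroxymethyl)acrylate
Product: 23 ethyl 2-{[(tert-butyldimethylsilyl)oxy]methyl}prop-2-enoate
Conditions: TBSCl, imidazole, CH2Cl2, 0 °C→rt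
Reagents that add atoms: tert-butyldimethylsilyl chloride, CC(C)(C)[Si](C)(C)Cl
Why: Imidazole-mediated silylation protects the primary allylic hydroxyl (future C15–O) as a base-stable ether.

Step 15
Reactants: 23 the silyl ether ester
Product: 24 2-{[(tert-butyldimethylsilyl)oxy]methyl}prop-2-enoic acid
Conditions: LiOH·H2O, THF/H2O, 0 °C→rt; then 1 M HCl to pH 4, 0 °C
Reagents that add atoms: lithium hydroxide, [Li+].[OH-]
Why: Saponification of the ethyl ester gives the acid, the primary silyl ether surviving the cold basic medium and the brief mildly acidic work-up.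

Step 16
Reactants: 21 the α-ketol; 24 the acrylic acid
Product: 26 (3R,5S)-5-[(2R,3S)-2-ethenyl-5-oxooxolan-3-yl]-3-methyl-2-oxo-5-[(triisopropylsilyl)oxy]pentan-3-yl 2-{[(tert-butyldimethylsilyl)oxy]methyl}prop-2-enoate, via trichlorobenzoic mixed anhydride 25 (not isolated)
Conditions: 24, 2,4,6-Cl3C6H2COCl, Et3N, toluene, rt; then 21, DMAP (3 equiv), toluene, rt→50 °C
Reagents that add atoms: none
Why: Yamaguchi esterification, in which DMAP opens the mixed anhydride to a highly electrophilic acylpyridinium ion, should acylate the tertiary C10 hydroxyl, the only free hydroxyl left, and the acid has no α-hydrogen so no ketene pathway interferes.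

Step 17
Reactants: 26 the diene ester
Product: 27 nine-membered keto lactone (4Z,6R,7S,8S,10R): ring O10–C3(=O)–C4(CH2OTBS)=C5–C6–C7–C8(OTIPS)–C9–C10(CH3)(COCH3) trans-fused at C6–C7 to the γ-lactone O6–C12(=O)–C11H2
Conditions: second-generation Hoveyda–Grubbs catalyst RuCl2(H2IMes)(=CH-C6H4-2-O-i-Pr) (15 mol%), 1,4-benzoquinone, toluene (1 mM), 90 °C
Reagents that add atoms: none
Why: Ring-closing metathesis initiated at the monosubstituted C6 vinyl group and terminated on the 1,1-disubstituted acrylate releases ethylene and forms the trisubstituted C4=C5 bond, whose Z geometry (C3 and C6 cis) is the only one a nine-membered ring can hold, with high dilution and the quaternary C10 favouring cyclisation over dimerisation.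

Step 18
Reactants: 27 the nine-membered keto lactone
Product: 29 bis-silyl furanone lactone (4Z,6R,7S,8S,10R): 3(2H)-furanone O–C10(CH3)–C1(=O)–C2H=C3 bridging the ten-membered carbocycle C1–C10 that carries C4(CH2OTBS)=C5 and C8–OTIPS and the trans-fused γ-lactone at C6–C7, via hemiketal 28 (not isolated)
Conditions: LiN(SiMe3)2 (2.2 equiv), THF, −78→−20 °C; AcOH; then PPTS (cat.), CH2Cl2, rt
Reagents that add atoms: none
Why: Proposed new method: the amide base removes a proton from the acetyl methyl group (C2), the lithium enolate adds to the lactone carbonyl C3, which the O–C10–C1 tether holds in a 5-exo-trig relationship, and the tetrahedral adduct is either protonated to hemiketal 28 or opens to the ten-membered 1,3-diketonate, both of which lose water with mild acid to give the same vinylogous ester. The closest known reactions are the base-induced Claisen cyclisation of open-chain α-acyloxy ketones to 3(2H)-furanones and the base isomerisation of keto lactones to cyclic 1,3-diketones; what is new is that the ester is a medium-ring lactone, so the O-to-C acyl shift is transannular. The furanone ring closes by the 5-exo attack at C3 followed by dehydration to C2=C3, and the ten-membered carbocycle C1–C10 closes in the same bond-forming event, that is through a five-membered and not a ten-membered transition state, the Z geometry of C4=C5 being inherited from 27. No stereocentre is formed or endangered (C10 is quaternary, C6 to C8 are not α to a carbonyl). The selectivity needed is chemoselective enolisation at C2 in the presence of the lactone α-CH2 (C11), which could reach C3 by a six-membered Dieckmann closure; it should be secured by the roughly five pKa units that separate a methyl ketone from a lactone, by a hindered base in slight excess at −78 °C, and by trapping of the product as the unreactive diketonate or hemiketal alkoxide. C4 is sp2, so the ester has no α-hydrogen and the butenolide-forming aldol of α-acyloxy ketones is excluded, and the bulky silyl group on O8 should prevent a 1,5-silyl shift to a C10 alkoxide.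

Step 19
Reactants: 29 the bis-silyl furanone lactone
Product: 32 α-methylene lactone (4Z,6R,7S,8S,10R): 29 with C11=C13H2, via Mannich base 30 (not isolated), via ammonium iodide 31 (not isolated)
Conditions: LiN(i-Pr)2 (1.2 equiv), THF, −78 °C; CH2=NMe2+ I−, −78 °C→rt; then MeI, CH2Cl2/MeOH, rt; then aq. NaHCO3, rt
Reagents that add atoms: N,N-dimethylmethyleneiminium iodide, C=[N+](C)C.[I-]
Why: Kinetic enolisation of the γ-lactone at C11 (the only CH2 α to a carbonyl that is left) and Mannich reaction with the iminium salt, followed by N-methylation and E1cB loss of trimethylamine, is the standard α-methylenation of lactones and installs C13 without a lasting stereocentre.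

Step 20
Reactants: 32 the α-methylene lactone
Product: 33 diol (4Z,6R,7R,8S,10R): 32 with free hydroxyls at C8 and C15
Conditions: HF·pyridine, pyridine, THF, 0 °C→rt
Reagents that add atoms: none
Why: Fluoride-mediated cleavage of both silyl ethers under buffered acidic conditions should spare the α-methylene lactone, which would suffer conjugate addition with basic fluoride sources.

Step 21
Reactants: 33 the diol
Product: 34 C15 monoacetate (4Z,6R,7R,8S,10R)
Conditions: Ac2O (1.1 equiv), 2,4,6-collidine, CH2Cl2, −20→0 °C
Reagents that add atoms: acetic anhydride, CC(=O)OC(C)=O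
Why: Acylation without a nucleophilic catalyst should differentiate the unhindered primary allylic C15 hydroxyl from the secondary C8 hydroxyl, which is flanked by the C7 branch and the quaternary C10.

Step 22
Reactants: 34 the monoacetate
Product: 35 target CNP0179932.1
Conditions: methacrylic anhydride, DMAP, Et3N, CH2Cl2, 0 °C→rt
Reagents that add atoms: methacrylic anhydride, CC(=C)C(=O)OC(=O)C(C)=C
Why: DMAP-catalysed acyl transfer to the remaining secondary hydroxyl gives the C8 methacrylate with retention at C8 and completes the target.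

**Compound list**

1 | (R)-citramalic acid | C[C@@](O)(CC(=O)O)C(=O)O | starting material
2 | 2-[(4R)-2,2,4-trimethyl-5-oxo-1,3-dioxolan-4-yl]acetic acid | OC(=O)C[C@@]1(C)OC(C)(C)OC1=O | intermediate
3 | (5R)-5-(2-hydroxyethyl)-2,2,5-trimethyl-1,3-dioxolan-4-one (not isolated) | OCC[C@@]1(C)OC(C)(C)OC1=O | intermediate
4 | (3R)-3-hydroxy-3-methyloxolan-2-one | C[C@@]1(O)CCOC1=O | intermediate
5 | (3R)-2,3-dimethyloxolane-2,3-diol, lactol (not isolated) | CC1(O)OCC[C@@]1(C)O | intermediate
6 | (3R)-3-methylpentane-1,3,4-triol (C4 epimers) | OCC[C@@](C)(O)C(C)O | intermediate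
7 | 2-[(4R)-2,2,4,5-tetramethyl-1,3-dioxolan-4-yl]ethan-1-ol | OCC[C@@]1(C)OC(C)(C)OC1C | intermediate
8 | 2-[(4R)-2,2,4,5-tetramethyl-1,3-dioxolan-4-yl]acetaldehyde | O=CC[C@@]1(C)OC(C)(C)OC1C | intermediate
9 | mono-tert-butyl succinate | CC(C)(C)OC(=O)CCC(=O)O | starting material
10 | (4R)-4-benzyl-1,3-oxazolidin-2-one | O=C1N[C@H](Cc2ccccc2)CO1 | starting material
11 | 4-(tert-butoxy)-4-oxobutanoic pivalic anhydride (not isolated) | CC(C)(C)OC(=O)CCC(=O)OC(=O)C(C)(C)C | intermediate
12 | tert-butyl 4-[(4R)-4-benzyl-2-oxo-1,3-oxazolidin-3-yl]-4-oxobutanoate | CC(C)(C)OC(=O)CCC(=O)N1[C@H](Cc2ccccc2)COC1=O | intermediate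
13 | (Z)-dibutylboron enolate of 12 (not isolated) | CCCCB(CCCC)O/C(=C\CC(=O)OC(C)(C)C)N1[C@H](Cc2ccccc2)COC1=O | intermediate
14 | tert-butyl (3R,4S)-3-{[(4R)-4-benzyl-2-oxo-1,3-oxazolidin-3-yl]carbonyl}-4-hydroxy-5-[(4R)-2,2,4,5-tetramethyl-1,3-dioxolan-4-yl]pentanoate | CC(C)(C)OC(=O)C[C@@H](C(=O)N1[C@H](Cc2ccccc2)COC1=O)[C@@H](O)C[C@@]1(C)OC(C)(C)OC1C | intermediate
15 | TIPS ether of 14 | CC(C)(C)OC(=O)C[C@@H](C(=O)N1[C@H](Cc2ccccc2)COC1=O)[C@@H](O[Si](C(C)C)(C(C)C)C(C)C)C[C@@]1(C)OC(C)(C)OC1C | intermediate
16 | tert-butyl (3S,4S)-3-(hydroxymethyl)-5-[(4R)-2,2,4,5-tetramethyl-1,3-dioxolan-4-yl]-4-[(triisopropylsilyl)oxy]pentanoate | CC(C)(C)OC(=O)C[C@@H](CO)[C@@H](O[Si](C(C)C)(C(C)C)C(C)C)C[C@@]1(C)OC(C)(C)OC1C | intermediate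
17 | tert-butyl (3R,4S)-3-formyl-5-[(4R)-2,2,4,5-tetramethyl-1,3-dioxolan-4-yl]-4-[(triisopropylsilyl)oxy]pentanoate | CC(C)(C)OC(=O)C[C@@H](C=O)[C@@H](O[Si](C(C)C)(C(C)C)C(C)C)C[C@@]1(C)OC(C)(C)OC1C | intermediate
18 | vinylmagnesium bromide | C=C[Mg]Br | starting material
19 | tert-butyl (3S,4R)-4-hydroxy-3-{(1S)-2-[(4R)-2,2,4,5-tetramethyl-1,3-dioxolan-4-yl]-1-[(triisopropylsilyl)oxy]ethyl}hex-5-enoate | CC(C)(C)OC(=O)C[C@@H]([C@H](O)C=C)[C@@H](O[Si](C(C)C)(C(C)C)C(C)C)C[C@@]1(C)OC(C)(C)OC1C | intermediate
20 | (4S,5R)-4-{(1S,3R)-3,4-dihydroxy-3-methyl-1-[(triisopropylsilyl)oxy]pentyl}-5-ethenyloxolan-2-one | C=C[C@H]1OC(=O)C[C@@H]1[C@@H](O[Si](C(C)C)(C(C)C)C(C)C)C[C@@](C)(O)C(C)O | intermediate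
21 | (4S,5R)-5-ethenyl-4-{(1S,3R)-3-hydroxy-3-methyl-4-oxo-1-[(triisopropylsilyl)oxy]pentyl}oxolan-2-one | C=C[C@H]1OC(=O)C[C@@H]1[C@@H](O[Si](C(C)C)(C(C)C)C(C)C)C[C@@](C)(O)C(C)=O | intermediate
22 | ethyl 2-(hydroxymethyl)acrylate | C=C(CO)C(=O)OCC | starting material
23 | ethyl 2-{[(tert-butyldimethylsilyl)oxy]methyl}prop-2-enoate | C=C(CO[Si](C)(C)C(C)(C)C)C(=O)OCC | intermediate
24 | 2-{[(tert-butyldimethylsilyl)oxy]methyl}prop-2-enoic acid | C=C(CO[Si](C)(C)C(C)(C)C)C(=O)O | intermediate
25 | mixed anhydride of 24 with 2,4,6-trichlorobenzoic acid (not isolated) | C=C(CO[Si](C)(C)C(C)(C)C)C(=O)OC(=O)c1c(Cl)cc(Cl)cc1Cl | intermediate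
26 | (3R,5S)-5-[(2R,3S)-2-ethenyl-5-oxooxolan-3-yl]-3-methyl-2-oxo-5-[(triisopropylsilyl)oxy]pentan-3-yl 2-{[(tert-butyldimethylsilyl)oxy]methyl}prop-2-enoate | C=C[C@H]1OC(=O)C[C@@H]1[C@@H](O[Si](C(C)C)(C(C)C)C(C)C)C[C@@](C)(OC(=O)C(=C)CO[Si](C)(C)C(C)(C)C)C(C)=O | intermediate
27 | nine-membered keto lactone (4Z,6R,7S,8S,10R), key-step precursor | CC(C)[Si](C(C)C)(C(C)C)O[C@H]1C[C@@](C(C)=O)(C)OC(=O)/C(CO[Si](C)(C)C(C)(C)C)=C\[C@H]2OC(=O)C[C@H]12 | intermediate
28 | C3 hemiketal of the Claisen adduct (not isolated) | CC(C)[Si](C(C)C)(C(C)C)O[C@H]1C[C@@]2(C)OC(O)(CC2=O)/C(CO[Si](C)(C)C(C)(C)C)=C\[C@H]2OC(=O)C[C@H]12 | intermediate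
29 | bis-silyl furanone lactone (4Z,6R,7S,8S,10R), key-step product | CC(C)[Si](C(C)C)(C(C)C)O[C@H]1C[C@@]2(C)OC(=CC2=O)/C(CO[Si](C)(C)C(C)(C)C)=C\[C@H]2OC(=O)C[C@H]12 | intermediate
30 | C11 dimethylaminomethyl lactone, Mannich base (not isolated) | CC(C)[Si](C(C)C)(C(C)C)O[C@H]1C[C@@]2(C)OC(=CC2=O)/C(CO[Si](C)(C)C(C)(C)C)=C\[C@H]2OC(=O)C(CN(C)C)[C@H]12 | intermediate
31 | trimethylammonium iodide of 30 (not isolated) | CC(C)[Si](C(C)C)(C(C)C)O[C@H]1C[C@@]2(C)OC(=CC2=O)/C(CO[Si](C)(C)C(C)(C)C)=C\[C@H]2OC(=O)C(C[N+](C)(C)C)[C@H]12.[I-] | intermediate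
32 | bis-silyl α-methylene lactone (4Z,6R,7S,8S,10R) | CC(C)[Si](C(C)C)(C(C)C)O[C@H]1C[C@@]2(C)OC(=CC2=O)/C(CO[Si](C)(C)C(C)(C)C)=C\[C@H]2OC(=O)C(=C)[C@H]12 | intermediate
33 | C8,C15-diol (4Z,6R,7R,8S,10R) | O[C@H]1C[C@@]2(C)OC(=CC2=O)/C(CO)=C\[C@H]2OC(=O)C(=C)[C@H]12 | intermediate
34 | C15 acetate with free C8 hydroxyl (4Z,6R,7R,8S,10R) | O[C@H]1C[C@@]2(C)OC(=CC2=O)/C(COC(C)=O)=C\[C@H]2OC(=O)C(=C)[C@H]12 | intermediate
35 | CNP0179932.1 (4Z,6R,7R,8S,10R) | C=C(C)C(=O)O[C@H]1C[C@@]2(C)OC(=CC2=O)/C(COC(C)=O)=C\[C@H]2OC(=O)C(=C)[C@H]12 | target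

**Step count.** Total: 22 steps. Longest linear sequence: 19 steps (1–5, 7–13, 16–22, from compound 1).

**Steps most likely to fail**

Step 18 (carries the label). What may go wrong: competing enolisation at C11 followed by six-membered Dieckmann attack on C3, or base-induced degradation of the strained lactone before the acyl shift. The fallback uses known chemistry, sets out from the open-chain ester 26 and returns at 29. Treating 26 with LiN(SiMe3)2 at −78 °C and then mild acid is the classical Claisen cyclisation of an α-acyloxy ketone whose acyl group has no α-hydrogen, and should give the open-chain 3(2H)-furanone diene F1. Ring-closing metathesis of F1 with the second-generation Hoveyda–Grubbs catalyst under high dilution then forms C4=C5 and closes the ten-membered carbocycle to 29. Only the order of the two ring closures is exchanged.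

Step 17. What may go wrong: oligomerisation by cross-metathesis at the vinyl group because the gem-disubstituted, electron-poor acrylate does not engage. The fallback sets out from 26 and returns at 27 with a redesigned diene. Selective removal of the primary TBS group of 26 (HF·pyridine buffered with pyridine, 0 °C, the TIPS ether staying) gives the allylic alcohol F2. Its free hydroxyl next to the hindered olefin is known to accelerate ruthenium metathesis at that double bond and removes the bulk of the silyl group. Ring closure of F2 under the conditions of step 17 should give the hydroxy lactone F3, and TBSCl with imidazole returns 27.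

Step 11. What may go wrong: poor facial selectivity in the Grignard addition, giving the C6 epimer. The fallback sets out from 17 and returns at 20 under thermodynamic instead of kinetic control. The mixture of 19 and its C6 epimer F4 is taken through step 12 to 20 and the cis-lactone F5. Pd(PPh3)4 (zerovalent palladium, THF, rt) then ionises the allylic C6–O bond of the vinyl lactone reversibly. The π-allyl carboxylate recloses after π-σ-π face exchange and should funnel F5 into the more stable trans-lactone 20.

**Further compounds**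

F1 | step 18 | open-chain furanone diene: (2R)-2-methyl-2-{(2S)-2-[(2R,3S)-2-ethenyl-5-oxooxolan-3-yl]-2-[(triisopropylsilyl)oxy]ethyl}-5-(3-{[tert-butyldimethylsilyl]oxy}prop-1-en-2-yl)furan-3(2H)-one | C=C[C@H]1OC(=O)C[C@@H]1[C@@H](O[Si](C(C)C)(C(C)C)C(C)C)C[C@@]1(C)OC(=CC1=O)C(=C)CO[Si](C)(C)C(C)(C)C
F2 | step 17 | C15-hydroxy diene (26 without the TBS group) | C=C[C@H]1OC(=O)C[C@@H]1[C@@H](O[Si](C(C)C)(C(C)C)C(C)C)C[C@@](C)(OC(=O)C(=C)CO)C(C)=O
F3 | step 17 | C15-hydroxy nine-membered keto lactone (27 without the TBS group) | CC(C)[Si](C(C)C)(C(C)C)O[C@H]1C[C@@](C(C)=O)(C)OC(=O)/C(CO)=C\[C@H]2OC(=O)C[C@H]12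
F4 | step 11 | C6 epimer of 19 | CC(C)(C)OC(=O)C[C@@H]([C@@H](O)C=C)[C@@H](O[Si](C(C)C)(C(C)C)C(C)C)C[C@@]1(C)OC(C)(C)OC1C
F5 | step 11 | cis-lactone diol (C6 epimer of 20) | C=C[C@@H]1OC(=O)C[C@@H]1[C@@H](O[Si](C(C)C)(C(C)C)C(C)C)C[C@@](C)(O)C(C)O
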